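**Plan**
- Numbering follows the name of 14. C1 = CBr(CH2Br), C2 = CHCl, C3 = CH2, C4 = CHCl, C5 = C(CH3)(CH=CHCl), C6 = CH2, and C1′/C2′ are the inner and outer vinyl carbons.
- Retrosynthetic cuts, in order: both C–Br bonds (Br2 on an exocyclic C1=CH2); C2–Cl (SN2 on an allylic alcohol made from a C1–C2 epoxide); C1=C2 together with C1′=C2′ in one metathesis event; C4–Cl; C5–C6 (enolate alkylation).
- Enabling feature: ring carbon C2 and vinyl carbon C1′ are the two ends of the chain C2–C3–C4–C5–C1′. A C2=C1′ double bond ties them into a cyclopentene (ring C5–C4–C3–C2=C1′) that holds the early stereocentres C4 and C5. A methallyl arm on C5 already contains C6, C1 and the later CH2Br carbon.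
- Forward: the five-membered ring comes first, from 2-methylcyclopentane-1,3-dione. A ring-rearrangement metathesis cleaves it at C2=C1′, closes the six-membered ring at C1=C2, and caps C1′ with CHCl from (Z)-1,2-dichloroethene. The halogens at C2, C1 and CH2 follow.
- Stereochemistry: C5 and C4 come from a catalytic desymmetrising reduction of the prochiral dione plus one SN2 inversion. C2 comes from face-selective epoxidation plus one SN2 inversion, C1 from axial opening of a bromonium ion, and the Z-alkene from the metathesis catalyst.

Key step: step 6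

Assumption: the oxazaborolidine in step 2 is taken to follow its usual large/small model, with the quaternary carbon as the large group. If the sense were opposite, the (R)-catalyst would be used.

Step 1
Reactants: 1 2-methylcyclopentane-1,3-dione; 2 3-bromo-2-methylprop-1-ene
Product: 3 2-methyl-2-(2-methylprop-2-en-1-yl)cyclopentane-1,3-dione
Conditions: NaOH (1 M aq), rt
Reagents that add atoms: none
Why: C-alkylation of the stabilised enolate of a 2-alkylcyclopentane-1,3-dione with a reactive allylic bromide in water is a standard reaction, creates the still prochiral quaternary carbon C5 and brings in C6, C1 and the later CH2Br carbon in one piece.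

Step 2
Reactants: 3 2-methyl-2-(2-methylprop-2-en-1-yl)cyclopentane-1,3-dione
Product: 4 (2R,3R)-3-hydroxy-2-methyl-2-(2-methylprop-2-en-1-yl)cyclopentan-1-one (OH cis to methallyl, trans to methyl)
Conditions: (S)-Me-CBS oxazaborolidine (20 mol%), catecholborane (1.1 equiv), PhNEt2, toluene, −60 °C; then MeOH, aq NaHCO3
Reagents that add atoms: none
Why: Desymmetrising Corey–Bakshi–Shibata reduction: the catalyst fixes the carbinol configuration (quaternary carbon as large group, R at C4), and of the two enantiotopic carbonyl groups the one reacts that can take this hydride from the methyl side, anti to the larger methallyl group, so that C4 and C5 are set together with OH cis to methallyl.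

Step 3
Reactants: 4 (2R,3R)-3-hydroxy-2-methyl-2-(2-methylprop-2-en-1-yl)cyclopentan-1-one
Product: 5 (2S,3S)-3-chloro-2-methyl-2-(2-methylprop-2-en-1-yl)cyclopentan-1-one (Cl cis to methyl)
Conditions: PPh3, CCl4, MeCN, 60 °C
Reagents that add atoms: carbon tetrachloride, ClC(Cl)(Cl)Cl
Why: Appel reaction in which chloride displaces the oxyphosphonium group by SN2 from the face that carries only the methyl group and so inverts C4; substitution at a cyclopentyl carbinol next to a quaternary carbon has close precedent in the inversion of 17β-hydroxy steroids, and loss of HCl by E1cB is excluded because the carbon between C=O and C–Cl bears no hydrogen.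

Step 4
Reactants: 5 (2S,3S)-3-chloro-2-methyl-2-(2-methylprop-2-en-1-yl)cyclopentan-1-one
Product: 7 (4S,5S)-4-chloro-5-methyl-5-(2-methylprop-2-en-1-yl)cyclopent-1-en-1-yl trifluoromethanesulfonate, via lithium enolate 6 (not isolated)
Conditions: LiHMDS, THF, −78 °C; then N-(5-chloropyridin-2-yl)bis(trifluoromethanesulfonimide), −78 to 0 °C
Reagents that add atoms: N-(5-chloropyridin-2-yl)bis(trifluoromethanesulfonimide), FC(F)(F)S(=O)(=O)N(c1ccc(Cl)cn1)S(=O)(=O)C(F)(F)F
Why: The ketone has a single enolisable position (C2), so kinetic deprotonation with a non-nucleophilic amide and O-sulfonylation give one enol triflate, and the absence of a nucleophile at C=O avoids a Grob-type fragmentation toward the C4–Cl bond.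

Step 5
Reactants: 7 (4S,5S)-4-chloro-5-methyl-5-(2-methylprop-2-en-1-yl)cyclopent-1-en-1-yl trifluoromethanesulfonate
Product: 8 (3S,4S)-4-chloro-3-methyl-3-(2-methylprop-2-en-1-yl)cyclopent-1-ene
Conditions: Pd(OAc)2 (5 mol%), PPh3 (10 mol%), HCO2H, n-Bu3N, DMF, 50 °C
Reagents that add atoms: none
Why: Palladium-catalysed formate reduction of an enol triflate (oxidative addition, decarboxylation of formate, C–H reductive elimination) is a standard ketone-to-alkene conversion that leaves the secondary chloride, the 1,1-disubstituted alkene and both stereocentres untouched.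

Step 6
Reactants: 8 (3S,4S)-4-chloro-3-methyl-3-(2-methylprop-2-en-1-yl)cyclopent-1-ene; 9 (Z)-1,2-dichloroethene
Product: 10 (4S,5S)-4-chloro-5-[(Z)-2-chloroethenyl]-1,5-dimethylcyclohex-1-ene
Conditions: pentafluorophenylimido Mo monoaryloxide pyrrolide neophylidene complex with a 2,6-diarylphenoxide (5–10 mol%), 9 (3 equiv), C6H6, 22–40 °C, dry N2 stream
Reagents that add atoms: none
Why: Proposed new method: the chloromethylidene [Mo]=CHCl that carries Z-selective cross-metathesis with 9 should add across the strained cis-alkene of 8 with CHCl bonding to C1′ and Mo to C2, cycloreversion then opens the five-membered ring to the chlorovinyl group and a C2 alkylidene, this alkylidene closes on the methallyl alkene, and the released [Mo]=CH2 is turned back into [Mo]=CHCl by 9 with loss of vinyl chloride. The closest known reaction types are the ring-rearrangement metathesis of cyclopentenes that bear an alkenyl side chain and the Mo-catalysed Z-selective cross-metathesis of alkenes with (Z)-1,2-dichloroethene, whose initiation already converts a neophylidene, an alkylidene on a quaternary carbon like C1′, into an alkenyl chloride. The one ring that is closed is the six-membered carbocycle, by ring-closing metathesis of a monosubstituted alkylidene onto a 1,1-disubstituted alkene, with the new C1=C2 bond endocyclic and trisubstituted. No sp3 stereocentre is formed and C4 and C5 lie outside the reacting bonds, while the Z geometry is controlled by the catalyst, whose large aryloxide and small imido ligand hold all metallacyclobutane substituents on one side. The step needs ring closure to win over simple capping and to be independent of the sense of ring opening, which the substrate secures because an alkylidene at C1′ could only close a cyclobutene and is therefore capped by 9, the C2 alkenyl chloride so formed can re-enter the cycle, and the quaternary C5 favours the six-ring closure. Release of cyclopentene strain, the low metathesis reactivity of the unstrained trisubstituted cyclohexene and escape of vinyl chloride should pull the equilibria to 10, and the substrate offers no Lewis-basic group to the catalyst.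

Step 7
Reactants: 10 (4S,5S)-4-chloro-5-[(Z)-2-chloroethenyl]-1,5-dimethylcyclohex-1-ene
Product: 11 (1R,3S,4S,6S)-4-chloro-3-[(Z)-2-chloroethenyl]-1,3-dimethyl-7-oxabicyclo[4.1.0]heptane (oxygen on the face of the C5 methyl group, anti to chlorovinyl and C4–Cl)
Conditions: mCPBA, NaHCO3, CH2Cl2, 0 °C
Reagents that add atoms: 3-chloroperoxybenzoic acid, OOC(=O)c1cccc(Cl)c1
Why: Prilezhaev epoxidation picks the electron-rich trisubstituted ring alkene over the deactivated chloroalkene, and the peracid should approach the face that carries only the C5 methyl group, anti to both the chlorovinyl group and the C4–Cl dipole, which sets the C2–O configuration.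

Step 8
Reactants: 11 (1R,3S,4S,6S)-4-chloro-3-[(Z)-2-chloroethenyl]-1,3-dimethyl-7-oxabicyclo[4.1.0]heptane
Product: 12 (1S,4S,5S)-5-chloro-4-[(Z)-2-chloroethenyl]-4-methyl-2-methylidenecyclohexan-1-ol (OH trans to both ring chlorine-bearing substituent faces, cis to the C5 methyl)
Conditions: Cp2TiCl2 (2.5 equiv), Mn dust, THF, rt; then 1 M HCl
Reagents that add atoms: none
Why: Titanocene(III)-mediated homolytic epoxide opening gives the tertiary C1 radical while the C2–O bond and its configuration are kept, and hydrogen-atom abstraction from the unhindered methyl group by a second Ti(III) gives the exo-methylene allylic alcohol, a known isomerisation of trisubstituted epoxides that tolerates alkyl and alkenyl chlorides.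

Step 9
Reactants: 12 (1S,4S,5S)-5-chloro-4-[(Z)-2-chloroethenyl]-4-methyl-2-methylidenecyclohexan-1-ol
Product: 13 (1S,2S,4R)-2,4-dichloro-1-[(Z)-2-chloroethenyl]-1-methyl-5-methylidenecyclohexane
Conditions: PPh3, hexachloroacetone, CH2Cl2, −20 to 0 °C
Reagents that add atoms: hexachloroacetone, ClC(Cl)(Cl)C(=O)C(Cl)(Cl)Cl
Why: Appel-type chlorination with PPh3/hexachloroacetone, the variant known to turn secondary allylic alcohols with a terminal =CH2 into unrearranged chlorides, runs by SN2 with inversion, so the axial C2–OH becomes the equatorial C2–Cl cis to C4–Cl.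

Step 10
Reactants: 13 (1S,2S,4R)-2,4-dichloro-1-[(Z)-2-chloroethenyl]-1-methyl-5-methylidenecyclohexane
Product: 14 (1S,2R,4S,5S)-1-bromo-1-(bromomethyl)-2,4-dichloro-5-[(Z)-2-chloroethenyl]-5-methylcyclohexane
Conditions: Br2 (1.0 equiv), CH2Cl2, −78 °C, dark
Reagents that add atoms: bromine, BrBr
Why: Ionic anti addition of bromine, in which the 1,1-disubstituted alkene is far more nucleophilic than the hindered chloroalkene and bromide opens the bromonium ion at tertiary C1 along the axial trajectory, so that the smaller Br becomes axial (cis to C2–Cl) and CH2Br equatorial, the arrangement that avoids a 1,3-diaxial contact between CH2Br and the chlorovinyl group.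

**Compound list**
1 | 2-methylcyclopentane-1,3-dione | CC1C(=O)CCC1=O | starting material
2 | 3-bromo-2-methylprop-1-ene | C=C(C)CBr | starting material
3 | 2-methyl-2-(2-methylprop-2-en-1-yl)cyclopentane-1,3-dione | CC1(CC(C)=C)C(=O)CCC1=O | intermediate
4 | (2R,3R)-3-hydroxy-2-methyl-2-(2-methylprop-2-en-1-yl)cyclopentan-1-one | C[C@]1(CC(C)=C)C(=O)CC[C@H]1O | intermediate
5 | (2S,3S)-3-chloro-2-methyl-2-(2-methylprop-2-en-1-yl)cyclopentan-1-one | C[C@]1(CC(C)=C)C(=O)CC[C@@H]1Cl | intermediate
6 | lithium enolate of 5 (not isolated) | C[C@]1(CC(C)=C)C([O-])=CC[C@@H]1Cl.[Li+] | intermediate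
7 | (4S,5S)-4-chloro-5-methyl-5-(2-methylprop-2-en-1-yl)cyclopent-1-en-1-yl trifluoromethanesulfonate | C[C@]1(CC(C)=C)C(OS(=O)(=O)C(F)(F)F)=CC[C@@H]1Cl | intermediate
8 | (3S,4S)-4-chloro-3-methyl-3-(2-methylprop-2-en-1-yl)cyclopent-1-ene | C[C@]1(CC(C)=C)C=CC[C@@H]1Cl | intermediate
9 | (Z)-1,2-dichloroethene | Cl/C=C\Cl | starting material
10 | (4S,5S)-4-chloro-5-[(Z)-2-chloroethenyl]-1,5-dimethylcyclohex-1-ene | C[C@@]1(/C=C\Cl)CC(C)=CC[C@@H]1Cl | intermediate
11 | (1R,3S,4S,6S)-4-chloro-3-[(Z)-2-chloroethenyl]-1,3-dimethyl-7-oxabicyclo[4.1.0]heptane | C[C@@]1(/C=C\Cl)C[C@@]2(C)O[C@H]2C[C@@H]1Cl | intermediate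
12 | (1S,4S,5S)-5-chloro-4-[(Z)-2-chloroethenyl]-4-methyl-2-methylidenecyclohexan-1-ol | C[C@@]1(/C=C\Cl)CC(=C)[C@@H](O)C[C@@H]1Cl | intermediate
13 | (1S,2S,4R)-2,4-dichloro-1-[(Z)-2-chloroethenyl]-1-methyl-5-methylidenecyclohexane | C[C@@]1(/C=C\Cl)CC(=C)[C@H](Cl)C[C@@H]1Cl | intermediate
14 | (1S,2R,4S,5S)-1-bromo-1-(bromomethyl)-2,4-dichloro-5-[(Z)-2-chloroethenyl]-5-methylcyclohexane | C[C@@]1(/C=C\Cl)C[C@@](Br)(CBr)[C@H](Cl)C[C@@H]1Cl | target

Total step count: 10. Longest linear sequence: 10 steps (from 1).

**Steps most likely to fail**

Step 6 (proposed new method).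
- What may go wrong: slow ring opening of the only mildly strained alkene, one end of which is neopentylic; decay of the chloromethylidene before turnover; capping of both alkene ends by 9 without ring closure; loss of Z purity by secondary metathesis.
- The fallback uses known chemistry, sets out from 5 and comes back at 10.
- 5 is silylated (TMSOTf, Et3N) to the trimethylsilyl enol ether F1.
- Rubottom oxidation with mCPBA attacks the electron-rich enol ether before the methallyl alkene and gives the α-hydroxy ketone F2.
- Pb(OAc)4 in MeOH cleaves the C2–C1′ bond to the aldehyde ester F3.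
- Wittig methylenation at −78 °C gives the diene ester F4.
- Ring-closing metathesis with a second-generation ruthenium catalyst forms the same C1=C2 bond in the cyclohexene ester F5.
- DIBAL-H gives the neopentylic alcohol F6, and Dess–Martin oxidation gives the aldehyde F7.
- A Wittig reaction with Ph3P=CHCl gives 10 after separation from its E isomer.

Step 3.
- What may go wrong: elimination toward C3, or a Wagner–Meerwein shift from the quaternary carbon, in place of substitution at the neopentylic carbinol.
- The fallback replaces the ionic substitution by a stereoconvergent radical chlorination. It sets out from 4 and comes back at 5.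
- 4 is acylated with methyl chlorooxoacetate to the mixed methyl oxalate F8.
- Hydrolysis with CsOH gives the caesium oxalate F9.
- Visible-light photoredox double decarboxylation (Ir photocatalyst) in the presence of ethyl trichloroacetate gives the planar C4 radical.
- This radical should take chlorine from the face of the small methyl group, anti to methallyl, and so give 5.

Step 10.
- What may go wrong: poor facial selectivity in the opening of the bromonium ion past the axial chlorovinyl group; ionisation or allylic transposition of the C2 chloride before addition; radical Z/E isomerisation of the chloroalkene.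
- The fallback forms the two C–Br bonds in separate events. It sets out from 13 and comes back at 14.
- NBS in aqueous acetone lets the small nucleophile water open the bromonium ion at C1 and gives the bromohydrin F10.
- Diastereomers can be separated at this stage, and unwanted material returned to 13 with zinc.
- HBr in CH2Cl2 then replaces the tertiary hydroxyl group with retention through anchimeric assistance of the neighbouring CH2Br bromine and gives 14.

**Further compounds**
F1 | step 6 | {[(4S,5S)-4-chloro-5-methyl-5-(2-methylprop-2-en-1-yl)cyclopent-1-en-1-yl]oxy}trimethylsilane | C[C@]1(CC(C)=C)C(O[Si](C)(C)C)=CC[C@@H]1Cl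
F2 | step 6 | (2S,3S)-3-chloro-5-hydroxy-2-methyl-2-(2-methylprop-2-en-1-yl)cyclopentan-1-one (epimers at the new carbinol carbon) | C[C@]1(CC(C)=C)C(=O)C(O)C[C@@H]1Cl
F3 | step 6 | methyl (2S,3S)-3-chloro-2-methyl-2-(2-methylprop-2-en-1-yl)-5-oxopentanoate | C[C@](CC(C)=C)(C(=O)OC)[C@@H](Cl)CC=O
F4 | step 6 | methyl (2S,3S)-3-chloro-2-methyl-2-(2-methylprop-2-en-1-yl)hex-5-enoate | C[C@](CC(C)=C)(C(=O)OC)[C@@H](Cl)CC=C
F5 | step 6 | methyl (1S,6S)-6-chloro-1,3-dimethylcyclohex-3-ene-1-carboxylate | C[C@@]1(C(=O)OC)CC(C)=CC[C@@H]1Cl
F6 | step 6 | [(1S,6S)-6-chloro-1,3-dimethylcyclohex-3-en-1-yl]methanol | C[C@@]1(CO)CC(C)=CC[C@@H]1Cl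
F7 | step 6 | (1S,6S)-6-chloro-1,3-dimethylcyclohex-3-ene-1-carbaldehyde | C[C@@]1(C=O)CC(C)=CC[C@@H]1Cl
F8 | step 3 | methyl (1R,2R)-2-methyl-2-(2-methylprop-2-en-1-yl)-3-oxocyclopentyl oxalate | C[C@]1(CC(C)=C)C(=O)CC[C@H]1OC(=O)C(=O)OC
F9 | step 3 | caesium (1R,2R)-2-methyl-2-(2-methylprop-2-en-1-yl)-3-oxocyclopentyl oxalate | C[C@]1(CC(C)=C)C(=O)CC[C@H]1OC(=O)C(=O)[O-].[Cs+]
F10 | step 10 | (1S,2R,4S,5S)-1-(bromomethyl)-2,4-dichloro-5-[(Z)-2-chloroethenyl]-5-methylcyclohexan-1-ol | C[C@@]1(/C=C\Cl)C[C@@](O)(CBr)[C@H](Cl)C[C@@H]1Cl
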